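**Retrosynthetic overview**

1. Target ⇐ C7 enol triflate: the C7=C8 alkene (triflate reduction), the C2 acetate, the C2,C3-cis-diol (OsO4 on a C2=C3 alkene) and the C4 methyl group (aldehyde enolate methylation) are added late to a trans-decalin.
2. Trans-decalin ⇐ cross-conjugated cyclohexadienone: dissolving-metal reduction sets H5 and H9 and leaves the C7–C8 enolate, which is trapped as the triflate.
3. Dienone ⇐ phenol by the C1–C10 disconnection: ring B is a benzene ring from the start and is never "formed"; ring A is the only ring that is closed, by anodic dearomatisation, when allylsilane carbon C1 attacks C10.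
4. Phenol ⇐ 2-bromo-m-xylene + side-chain zinc reagent (C13 from (R)-methyl hydrogen 3-methylglutarate) + (R)-β-silyl ester (C3 by Rh-catalysed conjugate addition), joined by Negishi coupling and ester α-arylation.
5. Enabling feature: in ring B the methyl-bearing C10 lies para to C7 and, like methyl-bearing C8, flanks C9, so ring B is a masked 2,4-dimethylphenol; C1 sits at the end of the arm C5–C4–C3–C2–C1, so a C3-silylated allyl group reaches C10 through a six-membered ring.

Key step: step 11

Remark 1: bicyclic compounds are named with labdane numbers (C1–C20; ring A = C1–C5, C10; ring B = C5–C10); "18-nor" means the C4 methyl group is still missing.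
Remark 2: in step 6 the BINAP antipode is the one that delivers the 3R ester; (S)-BINAP is assumed by analogy with additions to (E)-enoates.

**Route**

Step 1
Reactants: 1 (R)-5-methoxy-3-methyl-5-oxopentanoic acid ((R)-methyl hydrogen 3-methylglutarate)
Product: 3 (R)-4-methyloxan-2-one, via methyl (R)-5-hydroxy-3-methylpentanoate 2 (not isolated)
Conditions: BH3·SMe2, THF, 0 °C → rt; then TsOH (cat.), toluene, 60 °C
Reagents that add atoms: none
Why: Borane reduces the free acid chemoselectively beside the methyl ester and acid-catalysed lactonisation of 2 follows; the C13 stereocentre is not touched.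

Step 2
Reactants: 3 (R)-4-methyloxan-2-one
Product: 4 (S)-5-iodo-3-methylpentanoic acid
Conditions: Me3SiCl, NaI, MeCN, 70 °C; then H2O
Reagents that add atoms: sodium iodide, [Na+].[I-]
Why: Iodotrimethylsilane made in situ silylates the lactone carbonyl and iodide opens the ring by SN2 attack at the O–CH2 carbon (lactone cleavage to an ω-iodo acid); C13 is unchanged.

Step 3
Reactants: 4 (S)-5-iodo-3-methylpentanoic acid
Product: 5 tert-butyl (S)-5-iodo-3-methylpentanoate
Conditions: t-BuOC(=NH)CCl3, BF3·OEt2 (cat.), cyclohexane/CH2Cl2, rt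
Reagents that add atoms: tert-butyl 2,2,2-trichloroacetimidate, CC(C)(C)OC(=N)C(Cl)(Cl)Cl
Why: Acid-catalysed tert-butylation of the carboxylic acid by the trichloroacetimidate spares the primary iodide.

Step 4
Reactants: 5 tert-butyl (S)-5-iodo-3-methylpentanoate, 6 2-bromo-1,3-dimethylbenzene
Product: 8 tert-butyl (3R)-5-(2,6-dimethylphenyl)-3-methylpentanoate, via tert-butyl (S)-5-(iodozincio)-3-methylpentanoate 7 (not isolated)
Conditions: Zn dust, LiCl, THF, 40 °C; then 6, Pd(OAc)2 (2 mol %), SPhos (4 mol %), THF, 60 °C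
Reagents that add atoms: zinc, [Zn] (zinc atom of 7 only)
Why: Zinc insertion gives the ester-tolerant alkylzinc iodide 7, and Negishi coupling with a biarylphosphine ligand suited to di-ortho-substituted aryl bromides forms the aryl–C11 bond.

Step 5
Reactants: 8 tert-butyl (3R)-5-(2,6-dimethylphenyl)-3-methylpentanoate
Product: 9 tert-butyl (3R)-5-(3,5-dibromo-2,6-dimethylphenyl)-3-methylpentanoate
Conditions: Br2 (2.2 equiv), NaOAc, AcOH, rt → 40 °C, dark
Reagents that add atoms: bromine, BrBr
Why: Electrophilic aromatic bromination occurs twice at the two equivalent positions ortho to one methyl group and para to the other, giving the Cs-symmetric dibromide; the acetate buffer protects the tert-butyl ester from HBr.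

Step 6
Reactants: 10 ethyl (E)-3-(trimethylsilyl)acrylate, 11 potassium vinyltrifluoroborate
Product: 12 ethyl (3R)-3-(trimethylsilyl)pent-4-enoate
Conditions: [Rh(OH)(cod)]2 (1.5 mol %), (S)-BINAP (3.3 mol %), dioxane/H2O, 60 °C
Reagents that add atoms: none
Why: Hayashi–Miyaura rhodium-catalysed asymmetric 1,4-addition of the vinyl group to the (E)-β-silyl enoate; the BINAP–rhodium complex selects the enoate face and sets the silyl-bearing stereocentre (C3).

Step 7
Reactants: 12 ethyl (3R)-3-(trimethylsilyl)pent-4-enoate, 9 tert-butyl (3R)-5-(3,5-dibromo-2,6-dimethylphenyl)-3-methylpentanoate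
Product: 13 tert-butyl (3R)-5-{3-bromo-5-[(2S,3S)-1-ethoxy-1-oxo-3-(trimethylsilyl)pent-4-en-2-yl]-2,6-dimethylphenyl}-3-methylpentanoate (major C2′ epimer)
Conditions: LiNCy2 (2.2 equiv), toluene, −10 °C; then 9 (2.5 equiv, excess recovered), Pd(dba)2 (2 mol %), P(t-Bu)3 (2 mol %), rt; aq. NH4Cl, −78 °C
Reagents that add atoms: none
Why: Buchwald–Hartwig α-arylation of the lithium enolate of 12 at one of the two equivalent C–Br bonds of 9; the product enolate should be protonated on work-up anti to the β-silyl group (Fleming's rule), giving mainly the 2′S epimer, and this centre (C4) is erased again in step 15.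

Step 8
Reactants: 13 α-aryl ester
Product: 14 tert-butyl (3R)-5-{3-bromo-5-[(2S,3S)-1-hydroxy-3-(trimethylsilyl)pent-4-en-2-yl]-2,6-dimethylphenyl}-3-methylpentanoate
Conditions: LiBH4, THF, MeOH (1 equiv), 0 °C → rt
Reagents that add atoms: none
Why: LiBH4 reduces the ethyl ester to the primary alcohol while the tert-butyl ester, the aryl bromide and the allylsilane are inert.

Step 9
Reactants: 14 primary alcohol
Product: 15 tert-butyl (3R)-5-{3-bromo-5-[(2S,3S)-1-(tert-butyldimethylsilyloxy)-3-(trimethylsilyl)pent-4-en-2-yl]-2,6-dimethylphenyl}-3-methylpentanoate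
Conditions: t-BuMe2SiCl, imidazole, DMF, rt
Reagents that add atoms: tert-butyldimethylsilyl chloride, CC(C)(C)[Si](C)(C)Cl
Why: Silylation masks the side-arm oxygen, which would otherwise capture the C10 cation in step 11 as a five-membered ether.

Step 10
Reactants: 15 silyl ether
Product: 17 tert-butyl (3R)-5-{3-[(2S,3S)-1-(tert-butyldimethylsilyloxy)-3-(trimethylsilyl)pent-4-en-2-yl]-5-hydroxy-2,6-dimethylphenyl}-3-methylpentanoate, via aryl pinacol boronate 16 (not isolated)
Conditions: B2pin2, [Pd(dppf)Cl2] (3 mol %), KOAc, dioxane, 85 °C; then NaBO3·4H2O, THF/H2O, rt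
Reagents that add atoms: bis(pinacolato)diboron, CC1(C)OB(OC1(C)C)B1OC(C)(C)C(C)(C)O1 (boryl group of 16 only); sodium perborate, [Na+].[O-]OB=O (phenol oxygen)
Why: Miyaura borylation of the remaining aryl bromide and oxidation of the C–B bond deliver the phenol (oxygen on C7) without touching the allylsilane or the silyl ether.

Step 11
Reactants: 17 phenol
Product: 19 tert-butyl (4S,10R,13R)-19-(tert-butyldimethylsilyloxy)-7-oxo-18-norlabda-2,5,8-trien-15-oate, via phenoxonium cation 18 (not isolated)
Conditions: undivided cell, graphite anode, Pt cathode, constant current (2.2 F/mol), n-Bu4NBF4, 2,6-lutidine, (CF3)2CHOH/CH2Cl2 (1:4), 0 °C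
Reagents that add atoms: none
Why: Proposed new method: two-electron anodic oxidation of phenol 17 with loss of a proton gives phenoxonium cation 18, whose most electrophilic carbon is C10, para to oxygen; allylsilane terminus C1 attacks C10 and the β-silyl cation loses the silyl group to leave the C2=C3 alkene. The closest known reaction types are the oxidative Hosomi–Sakurai dearomatisation of 4-alkylphenols mediated by trivalent iodine and anodic phenol–alkene couplings. Ring A (C10–C1–C2–C3–C4–C5) closes in a 6-endo mode with respect to the allylsilane, ring B being the arene itself. The one new stereocentre, quaternary C10, is controlled by the silyl-bearing C3 centre through the anti-SE2′ rule: in the half-chair transition state the C–Si bond must stand antiperiplanar to the forming C1–C10 bond, which is possible on one arene face only. The step needs para over ortho attack (C10 against C6) and C- over O-trapping; the para position of the phenoxonium ion is the more electrophilic, the side-arm oxygen is silylated, and hexafluoroisopropanol is too weak a nucleophile to intercept the cation before the tethered allylsilane.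

Step 12
Reactants: 19 dienone
Product: 21 tert-butyl (4S,5R,9S,10R,13R)-19-(tert-butyldimethylsilyloxy)-7-(trifluoromethylsulfonyloxy)-18-norlabda-2,7-dien-15-oate, via Δ8-7-ketone 20 (not isolated)
Conditions: Li (5 equiv), NH3/THF, t-BuOH (1.0 equiv), −78 °C; isoprene; NH3 evaporated; then PhNTf2, THF, −78 → 0 °C
Reagents that add atoms: N-phenylbis(trifluoromethanesulfonimide), O=S(=O)(N(c1ccccc1)S(=O)(=O)C(F)(F)F)C(F)(F)F
Why: Birch-type dissolving-metal reduction: the less substituted C5=C6 enone goes first with axial protonation at C5 (H5 anti to the C10 methyl, trans ring fusion), tert-butanol releases enone 20, whose reduction with axial protonation at C9 places the side chain equatorial, and the regiodefined C7–C8 lithium enolate is trapped as the enol triflate.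

Step 13
Reactants: 21 enol triflate silyl ether
Product: 22 tert-butyl (4S,5R,9S,10R,13R)-19-hydroxy-7-(trifluoromethylsulfonyloxy)-18-norlabda-2,7-dien-15-oate
Conditions: HF·pyridine, pyridine, THF, 0 °C → rt
Reagents that add atoms: none
Why: Buffered fluoride cleaves the silyl ether and leaves the enol triflate and the tert-butyl ester intact.

Step 14
Reactants: 22 primary alcohol
Product: 23 tert-butyl (4S,5R,9S,10R,13R)-19-oxo-7-(trifluoromethylsulfonyloxy)-18-norlabda-2,7-dien-15-oate
Conditions: Dess–Martin periodinane, NaHCO3, CH2Cl2, 0 °C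
Reagents that add atoms: none
Why: Dess–Martin oxidation gives the β,γ-unsaturated aldehyde under buffered conditions; it is used at once, and the C4 centre is lost in the next step anyway.

Step 15
Reactants: 23 aldehyde
Product: 24 tert-butyl (4R,5S,9S,10S,13R)-19-oxo-7-(trifluoromethylsulfonyloxy)labda-2,7-dien-15-oate
Conditions: KOt-Bu (1.1 equiv), MeI (5 equiv), THF, −78 → −30 °C
Reagents that add atoms: iodomethane, CI
Why: Deconjugative α-methylation of the β,γ-unsaturated aldehyde through its potassium dienolate: iodomethane should attack C4 anti to the axial C10 methyl group, so the new methyl is equatorial and the formyl group axial, and the C2=C3 alkene stays in place.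

Step 16
Reactants: 24 quaternary aldehyde
Product: 25 tert-butyl (2S,3R,4S,5S,9S,10S,13R)-2,3-dihydroxy-19-oxo-7-(trifluoromethylsulfonyloxy)labd-7-en-15-oate
Conditions: OsO4 (2 mol %), N-methylmorpholine N-oxide, acetone/H2O, 0 °C → rt
Reagents that add atoms: N-methylmorpholine N-oxide, C[N+]1([O-])CCOCC1; water, O
Why: Upjohn dihydroxylation of the only electron-rich alkene (the tetrasubstituted enol triflate is inert) from the face opposite the axial C10 methyl and C4 formyl groups gives the 2,3-cis-diol of the target.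

Step 17
Reactants: 25 diol
Product: 26 tert-butyl (2S,3R,4S,5S,9S,10S,13R)-2-acetoxy-3-hydroxy-19-oxo-7-(trifluoromethylsulfonyloxy)labd-7-en-15-oate
Conditions: Ac2O (1.2 equiv), pyridine, CH2Cl2, 0 °C
Reagents that add atoms: acetic anhydride, CC(=O)OC(C)=O
Why: The equatorial C2 hydroxyl is acetylated selectively because the axial C3 hydroxyl is shielded by the quaternary C4 centre.

Step 18
Reactants: 26 monoacetate enol triflate
Product: 27 tert-butyl (2S,3R,4S,5S,9R,10S,13R)-2-acetoxy-3-hydroxy-19-oxolabd-7-en-15-oate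
Conditions: Pd(OAc)2 (5 mol %), PPh3 (10 mol %), HCO2H, n-Bu3N, DMF, 60 °C
Reagents that add atoms: none
Why: Palladium-catalysed formate reduction of the enol triflate (oxidative addition, hydride transfer from formate, reductive elimination) unveils the C7=C8 alkene regiospecifically.

Step 19
Reactants: 27 tert-butyl ester
Product: 28 target, (2S,3R,4S,5S,9R,10S,13R)-2-acetoxy-3-hydroxy-19-oxolabd-7-en-15-oic acid
Conditions: CF3CO2H/CH2Cl2 (1:4), 0 °C
Reagents that add atoms: none
Why: Acidolysis of the tert-butyl ester with loss of isobutene liberates the C15 acid without affecting the acetate, the aldehyde or the alkene.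

**Compound list**

1 | (R)-5-methoxy-3-methyl-5-oxopentanoic acid | OC(=O)C[C@@H](C)CC(=O)OC | starting material
2 | methyl (R)-5-hydroxy-3-methylpentanoate (not isolated) | COC(=O)C[C@H](C)CCO | intermediate
3 | (R)-4-methyloxan-2-one | O=C1C[C@H](C)CCO1 | intermediate
4 | (S)-5-iodo-3-methylpentanoic acid | OC(=O)C[C@H](C)CCI | intermediate
5 | tert-butyl (S)-5-iodo-3-methylpentanoate | CC(C)(C)OC(=O)C[C@H](C)CCI | intermediate
6 | 2-bromo-1,3-dimethylbenzene | Cc1cccc(C)c1Br | starting material
7 | tert-butyl (S)-5-(iodozincio)-3-methylpentanoate (not isolated) | CC(C)(C)OC(=O)C[C@H](C)CC[Zn]I | intermediate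
8 | tert-butyl (3R)-5-(2,6-dimethylphenyl)-3-methylpentanoate | CC(C)(C)OC(=O)C[C@H](C)CCc1c(C)cccc1C | intermediate
9 | tert-butyl (3R)-5-(3,5-dibromo-2,6-dimethylphenyl)-3-methylpentanoate | CC(C)(C)OC(=O)C[C@H](C)CCc1c(C)c(Br)cc(Br)c1C | intermediate
10 | ethyl (E)-3-(trimethylsilyl)acrylate | CCOC(=O)/C=C/[Si](C)(C)C | starting material
11 | potassium vinyltrifluoroborate | C=C[B-](F)(F)F.[K+] | starting material
12 | ethyl (3R)-3-(trimethylsilyl)pent-4-enoate | CCOC(=O)C[C@@H]([Si](C)(C)C)C=C | intermediate
13 | α-aryl ester (see step 7) | CCOC(=O)[C@@H]([C@@H]([Si](C)(C)C)C=C)c1cc(Br)c(C)c(CC[C@@H](C)CC(=O)OC(C)(C)C)c1C | intermediate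
14 | primary alcohol (see step 8) | OC[C@@H]([C@@H]([Si](C)(C)C)C=C)c1cc(Br)c(C)c(CC[C@@H](C)CC(=O)OC(C)(C)C)c1C | intermediate
15 | silyl ether aryl bromide (see step 9) | CC(C)(C)[Si](C)(C)OC[C@@H]([C@@H]([Si](C)(C)C)C=C)c1cc(Br)c(C)c(CC[C@@H](C)CC(=O)OC(C)(C)C)c1C | intermediate
16 | aryl pinacol boronate (not isolated) | CC(C)(C)[Si](C)(C)OC[C@@H]([C@@H]([Si](C)(C)C)C=C)c1cc(B2OC(C)(C)C(C)(C)O2)c(C)c(CC[C@@H](C)CC(=O)OC(C)(C)C)c1C | intermediate
17 | phenol, key-step substrate (see step 10) | CC(C)(C)[Si](C)(C)OC[C@@H]([C@@H]([Si](C)(C)C)C=C)c1cc(O)c(C)c(CC[C@@H](C)CC(=O)OC(C)(C)C)c1C | intermediate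
18 | phenoxonium cation, drawn as the C10 carbocation (not isolated) | CC(C)(C)[Si](C)(C)OC[C@@H]([C@@H]([Si](C)(C)C)C=C)C1=CC(=O)C(C)=C(CC[C@@H](C)CC(=O)OC(C)(C)C)[C+]1C | intermediate
19 | tert-butyl (4S,10R,13R)-19-(tert-butyldimethylsilyloxy)-7-oxo-18-norlabda-2,5,8-trien-15-oate | C=1C[C@@]2(C)C(CC[C@@H](C)CC(=O)OC(C)(C)C)=C(C)C(=O)C=C2[C@@H](CO[Si](C)(C)C(C)(C)C)C=1 | intermediate
20 | tert-butyl (4S,5R,10R,13R)-19-(tert-butyldimethylsilyloxy)-7-oxo-18-norlabda-2,8-dien-15-oate (not isolated) | C=1C[C@@]2(C)C(CC[C@@H](C)CC(=O)OC(C)(C)C)=C(C)C(=O)C[C@@H]2[C@@H](CO[Si](C)(C)C(C)(C)C)C=1 | intermediate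
21 | enol triflate silyl ether (see step 12) | C=1C[C@@]2(C)[C@H](CC[C@@H](C)CC(=O)OC(C)(C)C)C(C)=C(OS(=O)(=O)C(F)(F)F)C[C@@H]2[C@@H](CO[Si](C)(C)C(C)(C)C)C=1 | intermediate
22 | enol triflate alcohol (see step 13) | C=1C[C@@]2(C)[C@H](CC[C@@H](C)CC(=O)OC(C)(C)C)C(C)=C(OS(=O)(=O)C(F)(F)F)C[C@@H]2[C@@H](CO)C=1 | intermediate
23 | enol triflate aldehyde (see step 14) | C=1C[C@@]2(C)[C@H](CC[C@@H](C)CC(=O)OC(C)(C)C)C(C)=C(OS(=O)(=O)C(F)(F)F)C[C@@H]2[C@@H](C=O)C=1 | intermediate
24 | C4-methylated aldehyde (see step 15) | C=1C[C@@]2(C)[C@H](CC[C@@H](C)CC(=O)OC(C)(C)C)C(C)=C(OS(=O)(=O)C(F)(F)F)C[C@@H]2[C@](C)(C=O)C=1 | intermediate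
25 | 2,3-diol (see step 16) | O[C@H]1C[C@@]2(C)[C@H](CC[C@@H](C)CC(=O)OC(C)(C)C)C(C)=C(OS(=O)(=O)C(F)(F)F)C[C@@H]2[C@](C)(C=O)[C@H]1O | intermediate
26 | 2-acetate (see step 17) | CC(=O)O[C@H]1C[C@@]2(C)[C@H](CC[C@@H](C)CC(=O)OC(C)(C)C)C(C)=C(OS(=O)(=O)C(F)(F)F)C[C@@H]2[C@](C)(C=O)[C@H]1O | intermediate
27 | tert-butyl ester of the target (see step 18) | CC(=O)O[C@H]1C[C@@]2(C)[C@H](CC[C@@H](C)CC(=O)OC(C)(C)C)C(C)=CC[C@@H]2[C@](C)(C=O)[C@H]1O | intermediate
28 | (2S,3R,4S,5S,9R,10S,13R)-2-acetoxy-3-hydroxy-19-oxolabd-7-en-15-oic acid | CC(=O)O[C@H]1C[C@@]2(C)[C@H](CC[C@@H](C)CC(=O)O)C(C)=CC[C@@H]2[C@](C)(C=O)[C@H]1O | target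

**Step count and risks**

Total: 19 steps. Longest linear sequence: 18 steps (steps 1–5 and 7–19); step 6 is a one-step branch.

Most likely to fail:

1. Step 11 (the proposed new method). The phenoxonium ion may be diverted: attack of C1 at C6 with rearomatisation, proton loss from the C10 methyl group to a quinone methide, or oxidation of the allylsilane at the anode. The fallback uses known chemistry, sets out from 17 and comes back at 19. Oxidative dearomatisation of 17 with PhI(OAc)2 in methanol should give the isolable para-quinol methyl ether, the 10-methoxy dienone F1. Its ionisation with BF3·OEt2 in CH2Cl2 at −78 °C regenerates the C10 cation away from any oxidant, and intramolecular Sakurai allylation then closes ring A to 19.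

2. Step 12. The double reduction may stop at enone 20, may over-reduce the tert-butyl ester, or the enolate may equilibrate before trapping so that the triflate forms towards C6. The fallback sets out from 19 and comes back at 21. Reduction with excess Li in NH3 followed by NH4Cl quench goes all the way to the saturated 7-ketone F2 (8-methyl equatorial after equilibration). Thermodynamic enol triflate formation with Tf2O and 2,6-di-tert-butyl-4-methylpyridine towards the more substituted C8 then gives 21.

3. Step 15. The dienolate may be methylated on oxygen or at C2, may condense with unreacted aldehyde, or may be attacked with poor facial selectivity. The fallback sets out from 23 and comes back at 24 and avoids a free enolate (Conia methylation). Soft enolisation with Me3SiOTf/Et3N gives the trimethylsilyl dienol ether F3. Simmons–Smith cyclopropanation (Et2Zn, CH2I2) of the electron-rich enol ether double bond from the face opposite the C10 methyl group gives siloxycyclopropane F4. Ring opening with K2CO3 in methanol delivers the C4 methyl group and the aldehyde of 24.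

**Further compounds**

F1 | step 11 | tert-butyl (3R)-5-{3-[(2S,3S)-1-(tert-butyldimethylsilyloxy)-3-(trimethylsilyl)pent-4-en-2-yl]-6-methoxy-2,6-dimethyl-5-oxocyclohexa-1,3-dien-1-yl}-3-methylpentanoate (10-methoxy dienone, C10 epimers) | COC1(C)C(CC[C@@H](C)CC(=O)OC(C)(C)C)=C(C)C(=O)C=C1[C@@H](CO[Si](C)(C)C(C)(C)C)[C@@H]([Si](C)(C)C)C=C
F2 | step 12 | tert-butyl (4S,5R,8R,9R,10R,13R)-19-(tert-butyldimethylsilyloxy)-7-oxo-18-norlabd-2-en-15-oate | C=1C[C@@]2(C)[C@H](CC[C@@H](C)CC(=O)OC(C)(C)C)[C@@H](C)C(=O)C[C@@H]2[C@@H](CO[Si](C)(C)C(C)(C)C)C=1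
F3 | step 15 | trimethylsilyl dienol ether of 23 (C4=C19 enol ether, geometry not defined) | C=1C[C@@]2(C)[C@H](CC[C@@H](C)CC(=O)OC(C)(C)C)C(C)=C(OS(=O)(=O)C(F)(F)F)C[C@@H]2C(=CO[Si](C)(C)C)C=1
F4 | step 15 | siloxycyclopropane spiro-fused at C4 (new CH2 on the face opposite the C10 methyl; C19 epimers) | C=1C[C@@]2(C)[C@H](CC[C@@H](C)CC(=O)OC(C)(C)C)C(C)=C(OS(=O)(=O)C(F)(F)F)C[C@@H]2[C@@]3(CC3O[Si](C)(C)C)C=1
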